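The ring A arm, C7(OH)–C8(ring A)–C9H2OH with O7 anti to ring A and C7 benzylic to the para-oxygenated guaiacyl ring, is read as an opened trans-4,5-diaryl-1,3-dioxane. Disconnecting C8–C9 and C7–O leads to an (E)-stilbene and two formaldehyde units. One asymmetric Prins step forms both bonds, the ring and both stereocentres, and leaves the diol masked. The precursor is an (S)-β-benzyl-γ-butyrolactone whose ring A carries an electron-poor pivalate and, through the stilbene, an O-benzyl guaiacyl ring that steers the cation to C7. A separately made dihydrobenzofuran benzyl bromide is then joined by trans-selective lactone alkylation.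

Key step: step 8

Assumption: the antipodes of two chiral catalysts (steps 3 and 14) are named by analogy with simpler substrates; for these and the catalyst of step 8, whichever antipode delivers the configuration drawn is the one meant.

Labels: ring A is the aryl ring carrying the lactone CH2; ring G is the guaiacyl ring on C7; C7, C8 and C9 are the carbinol, methine and CH2OH carbons of the ring A arm.

Stereochemical check: the (4S,5S)-trans-dioxane maps onto the (7S,8S) arm of the target, and the (S) centre of the monosubstituted lactone becomes C4 of the (3S,4S) lactone, so no configuration has to be changed.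

Step 1
Reactants: 1 5-bromovanillin (3-bromo-4-hydroxy-5-methoxybenzaldehyde)
Product: 2 3-bromo-5-methoxy-4-(methoxymethoxy)benzaldehyde
Conditions: MOMCl, K2CO3, DMF, 0 °C → rt
Reagents that add atoms: chloromethyl methyl ether, COCCl
Why: Williamson O-alkylation of the acidic phenol gives an acetal ether that withstands the alkoxide of the next step and is shed later by acid.

Step 2
Reactants: 2 3-bromo-5-methoxy-4-(methoxymethoxy)benzaldehyde; 3 dimethyl succinate
Product: 4 (E)-4-[3-bromo-5-methoxy-4-(methoxymethoxy)phenyl]-3-(methoxycarbonyl)but-3-enoic acid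
Conditions: NaOMe, MeOH, reflux; then aq. HCl, 0 °C
Reagents that add atoms: none
Why: Stobbe condensation, in which the succinate enolate adds to the non-enolisable aldehyde and the lactonisation–ring-opening sequence delivers the (E)-alkylidene half-ester with the free acid on the CH2 arm.

Step 3
Reactants: 4 (E)-4-[3-bromo-5-methoxy-4-(methoxymethoxy)phenyl]-3-(methoxycarbonyl)but-3-enoic acid
Product: 5 (S)-4-[3-bromo-5-methoxy-4-(methoxymethoxy)phenyl]-3-(methoxycarbonyl)butanoic acid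
Conditions: H2 (5 bar), [Rh(cod)((R,R)-Et-DuPhos)]BF4 (1 mol %), NaOMe (10 mol %), MeOH, rt
Reagents that add atoms: none
Why: Rhodium–bisphosphine asymmetric hydrogenation of an itaconate-type half-ester, where two-point binding through alkene and carboxylate lets the ligand choose the alkene face and set C3 as S while aryl bromide and MOM ether stay inert.

Step 4
Reactants: 5 (S)-4-[3-bromo-5-methoxy-4-(methoxymethoxy)phenyl]-3-(methoxycarbonyl)butanoic acid
Product: 7 (S)-4-(3-bromo-4-hydroxy-5-methoxybenzyl)dihydrofuran-2(3H)-one, via hydroxy acid potassium salt 6 (not isolated)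
Conditions: KOH (1 equiv), EtOH; CaCl2, NaBH4, −10 °C → rt; then 3 M HCl, THF, 50 °C
Reagents that add atoms: none
Why: Chemoselective calcium borohydride reduction of the ester beside the unreactive carboxylate, then acid-driven γ-lactonisation, is the standard passage from such half-esters to β-benzyl butyrolactones; the same acid hydrolyses the aryl MOM acetal, and the stereocentre, now β to the carbonyl, cannot epimerise.

Step 5
Reactants: 7 (S)-4-(3-bromo-4-hydroxy-5-methoxybenzyl)dihydrofuran-2(3H)-one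
Product: 8 2-bromo-6-methoxy-4-{[(S)-5-oxotetrahydrofuran-3-yl]methyl}phenyl pivalate
Conditions: PivCl, Et3N, DMAP (cat.), CH2Cl2, 0 °C → rt
Reagents that add atoms: pivaloyl chloride, CC(C)(C)C(Cl)=O
Why: DMAP-catalysed O-acylation of the hindered phenol installs a robust acyl group that makes the ring A oxygen a poor donor for the key step and survives the hot amine base of the coupling.

Step 6
Reactants: 9 4-(benzyloxy)-3-methoxybenzaldehyde
Product: 10 4-benzyloxy-3-methoxystyrene
Conditions: Ph3PCH3Br, KOtBu, THF, 0 °C → rt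
Reagents that add atoms: methyltriphenylphosphonium bromide, C[P+](c1ccccc1)(c1ccccc1)c1ccccc1.[Br-]
Why: Wittig methylenation of a non-enolisable aromatic aldehyde with the unstabilised ylide.

Step 7
Reactants: 8 2-bromo-6-methoxy-4-{[(S)-5-oxotetrahydrofuran-3-yl]methyl}phenyl pivalate; 10 4-benzyloxy-3-methoxystyrene
Product: 11 2-[(E)-2-(4-benzyloxy-3-methoxyphenyl)ethenyl]-6-methoxy-4-{[(S)-5-oxotetrahydrofuran-3-yl]methyl}phenyl pivalate
Conditions: Pd2(dba)3 (2.5 mol %), [HP(t-Bu)3]BF4 (10 mol %), Cy2NMe, 1,4-dioxane, 80 °C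
Reagents that add atoms: none
Why: Heck reaction, in which zerovalent palladium inserts into the C–Br bond, the styrene inserts at its terminal carbon and syn-β-hydride elimination gives the (E)-stilbene, the bulky electron-rich phosphine coping with the ortho-substituted bromide.

Step 8
Reactants: 11 2-[(E)-2-(4-benzyloxy-3-methoxyphenyl)ethenyl]-6-methoxy-4-{[(S)-5-oxotetrahydrofuran-3-yl]methyl}phenyl pivalate; 12 formaldehyde (as paraformaldehyde; two units are incorporated)
Product: 13 2-[(4S,5S)-4-(4-benzyloxy-3-methoxyphenyl)-1,3-dioxan-5-yl]-6-methoxy-4-{[(S)-5-oxotetrahydrofuran-3-yl]methyl}phenyl pivalate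
Conditions: (CH2O)n (6 equiv), chiral confined BINOL-derived imidodiphosphorimidate Brønsted acid (5 mol %), CHCl3–cyclohexane, 0 → 25 °C
Reagents that add atoms: none
Why: Proposed new method: the confined acid protonates a formaldehyde oligomer; C8 of the stilbene (the carbon on ring A) attacks the resulting oxocarbenium to form C8–C9 while positive charge develops at C7 and is delocalised into the para-benzyloxy ring, and the terminal hemiacetal oxygen of the second formaldehyde unit then bonds to C7. The closest known reactions are the acid-mediated Prins reaction of 1-arylpropenes and stilbenes with formaldehyde, which gives trans-4-aryl-5-substituted 1,3-dioxanes, and the imidodiphosphorimidate-catalysed enantioselective Prins reaction of styrenes with paraformaldehyde; enantiocontrol on a 1,2-diaryl alkene is the untested part. The 1,3-dioxane closes by attack of oxygen on the benzylic cation through a six-membered chair (6-exo-trig with respect to the quinoid C7=C(aryl) bond). C8 is set by the alkene face that the chiral counter-anion leaves open (catalyst control; the remote lactone centre has no influence), and C7 follows from C8 because both aryl groups sit equatorial in the closing chair, the same trans outcome that suprafacial addition to the E-alkene would give. The step needs C–C bond formation at C8 and not at C7, which the strong para-alkoxy donor on ring G against the acylated ortho-oxygen on ring A should secure, and it needs the arenes and the lactone to stay untouched, which the absence of free phenols and the mild confined acid should secure.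

Step 9
Reactants: 13 2-[(4S,5S)-4-(4-benzyloxy-3-methoxyphenyl)-1,3-dioxan-5-yl]-6-methoxy-4-{[(S)-5-oxotetrahydrofuran-3-yl]methyl}phenyl pivalate
Product: 15 (S)-4-{3-[(4S,5S)-4-(4-benzyloxy-3-methoxyphenyl)-1,3-dioxan-5-yl]-4-hydroxy-5-methoxybenzyl}dihydrofuran-2(3H)-one, via ring-opened dilithium salt 14 (not isolated)
Conditions: LiOH, THF–H2O, 45 °C; then 1 M HCl to pH 2, rt
Reagents that add atoms: none
Why: Ester saponification removes the hindered aryl pivalate and opens the lactone to its hydroxy carboxylate, which relactonises on acidification, while the formaldehyde acetal is stable to base and to dilute acid.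

Step 10
Reactants: 15 (S)-4-{3-[(4S,5S)-4-(4-benzyloxy-3-methoxyphenyl)-1,3-dioxan-5-yl]-4-hydroxy-5-methoxybenzyl}dihydrofuran-2(3H)-one
Product: 16 (S)-4-{4-(benzyloxy)-3-[(4S,5S)-4-(4-benzyloxy-3-methoxyphenyl)-1,3-dioxan-5-yl]-5-methoxybenzyl}dihydrofuran-2(3H)-one
Conditions: BnBr, K2CO3, DMF, rt
Reagents that add atoms: benzyl bromide, BrCc1ccccc1
Why: Williamson benzylation of the phenoxide gives a base-stable ether that keeps the ring A oxygen from attacking C7 later and leaves with the other benzyl ethers in the last step.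

Step 11
Reactants: 17 methyl 4-hydroxy-3-iodo-5-methoxybenzoate (methyl 5-iodovanillate); 18 [4-(benzyloxy)-3-methoxyphenyl]methanol
Product: 19 methyl 4-{[4-(benzyloxy)-3-methoxybenzyl]oxy}-3-iodo-5-methoxybenzoate
Conditions: PPh3, DIAD, THF, 0 °C → rt
Reagents that add atoms: none
Why: Mitsunobu etherification, in which the acidic iodophenol displaces the activated primary benzylic alcohol and so installs the benzylic CH2 that becomes C2 of the dihydrobenzofuran.

Step 12
Reactants: 19 methyl 4-{[4-(benzyloxy)-3-methoxybenzyl]oxy}-3-iodo-5-methoxybenzoate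
Product: 20 methyl 4-{[4-(benzyloxy)-3-methoxybenzyl]oxy}-3-methoxy-5-(2-methoxy-2-oxoethyl)benzoate
Conditions: BrZnCH2CO2Me, Pd2(dba)3 (2 mol %), XPhos (8 mol %), THF, 50 °C
Reagents that add atoms: (2-methoxy-2-oxoethyl)zinc bromide, COC(=O)C[Zn]Br
Why: Negishi-type cross-coupling of a Reformatsky reagent with the aryl iodide installs the arylacetate directly, the zinc enolate being too mild to attack the benzoate.

Step 13
Reactants: 20 methyl 4-{[4-(benzyloxy)-3-methoxybenzyl]oxy}-3-methoxy-5-(2-methoxy-2-oxoethyl)benzoate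
Product: 21 methyl 4-{[4-(benzyloxy)-3-methoxybenzyl]oxy}-3-(1-diazo-2-methoxy-2-oxoethyl)-5-methoxybenzoate
Conditions: p-ABSA, DBU, MeCN, 0 °C → rt
Reagents that add atoms: 4-acetamidobenzenesulfonyl azide, CC(=O)Nc1ccc(cc1)S(=O)(=O)N=[N+]=[N-]
Why: Regitz diazo transfer, in which the arylacetate enolate attacks the sulfonyl azide and loses the sulfonamide to give the donor–acceptor diazo ester.

Step 14
Reactants: 21 methyl 4-{[4-(benzyloxy)-3-methoxybenzyl]oxy}-3-(1-diazo-2-methoxy-2-oxoethyl)-5-methoxybenzoate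
Product: 23 dimethyl (2R,3R)-2-[4-(benzyloxy)-3-methoxyphenyl]-7-methoxy-2,3-dihydro-1-benzofuran-3,5-dicarboxylate (trans), via cis-diester 22 (not isolated)
Conditions: Rh2(S-PTTL)4 (1 mol %), toluene, −60 °C, slow addition; then NaOMe (0.3 equiv), MeOH, 0 °C → rt
Reagents that add atoms: none
Why: Intramolecular 1,5 C–H insertion of the chiral dirhodium carbenoid into the electron-rich benzylic ether C–H bond forms C2–C3 with catalyst-controlled configuration at C2 (R) and cis geometry, and methoxide then epimerises only the enolisable C3 to the more stable trans diester.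

Step 15
Reactants: 23 dimethyl (2R,3R)-2-[4-(benzyloxy)-3-methoxyphenyl]-7-methoxy-2,3-dihydro-1-benzofuran-3,5-dicarboxylate
Product: 24 {(2R,3S)-2-[4-(benzyloxy)-3-methoxyphenyl]-7-methoxy-2,3-dihydro-1-benzofuran-3,5-diyl}dimethanol
Conditions: LiAlH4, THF, 0 °C
Reagents that add atoms: none
Why: Hydride reduction of both esters gives the diol and removes the acidity at C3, so the trans relationship is fixed from here on (the descriptor changes to 3S by priority only).

Step 16
Reactants: 24 {(2R,3S)-2-[4-(benzyloxy)-3-methoxyphenyl]-7-methoxy-2,3-dihydro-1-benzofuran-3,5-diyl}dimethanol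
Product: 25 (2R,3S)-2-[4-(benzyloxy)-3-methoxyphenyl]-3-(hydroxymethyl)-7-methoxy-2,3-dihydro-1-benzofuran-5-carbaldehyde
Conditions: MnO2, CH2Cl2, rt
Reagents that add atoms: none
Why: Manganese dioxide oxidises only the benzylic alcohol, which tells the two primary alcohols apart without any selectivity problem.

Step 17
Reactants: 25 (2R,3S)-2-[4-(benzyloxy)-3-methoxyphenyl]-3-(hydroxymethyl)-7-methoxy-2,3-dihydro-1-benzofuran-5-carbaldehyde
Product: 26 (2R,3S)-2-[4-(benzyloxy)-3-methoxyphenyl]-7-methoxy-3-[(methoxymethoxy)methyl]-2,3-dihydro-1-benzofuran-5-carbaldehyde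
Conditions: MOMCl, i-Pr2NEt, CH2Cl2, 0 °C → rt
Reagents that add atoms: chloromethyl methyl ether, COCCl
Why: Base-mediated acetal ether formation on the remaining primary alcohol; MOM is chosen because it leaves under the same reagent that later opens the dioxane.

Step 18
Reactants: 26 (2R,3S)-2-[4-(benzyloxy)-3-methoxyphenyl]-7-methoxy-3-[(methoxymethoxy)methyl]-2,3-dihydro-1-benzofuran-5-carbaldehyde
Product: 27 {(2R,3S)-2-[4-(benzyloxy)-3-methoxyphenyl]-7-methoxy-3-[(methoxymethoxy)methyl]-2,3-dihydro-1-benzofuran-5-yl}methanol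
Conditions: NaBH4, MeOH–THF, 0 °C
Reagents that add atoms: none
Why: Borohydride reduction of the aryl aldehyde to the benzylic alcohol.

Step 19
Reactants: 27 {(2R,3S)-2-[4-(benzyloxy)-3-methoxyphenyl]-7-methoxy-3-[(methoxymethoxy)methyl]-2,3-dihydro-1-benzofuran-5-yl}methanol
Product: 28 (2R,3S)-2-[4-(benzyloxy)-3-methoxyphenyl]-5-(bromomethyl)-7-methoxy-3-[(methoxymethoxy)methyl]-2,3-dihydro-1-benzofuran
Conditions: CBr4, PPh3, CH2Cl2, 0 °C
Reagents that add atoms: carbon tetrabromide, BrC(Br)(Br)Br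
Why: Appel bromination under neutral conditions gives the reactive para-alkoxybenzyl bromide without harming the MOM ether or the benzylic ring ether; it is used at once.

Step 20
Reactants: 16 (S)-4-{4-(benzyloxy)-3-[(4S,5S)-4-(4-benzyloxy-3-methoxyphenyl)-1,3-dioxan-5-yl]-5-methoxybenzyl}dihydrofuran-2(3H)-one; 28 (2R,3S)-2-[4-(benzyloxy)-3-methoxyphenyl]-5-(bromomethyl)-7-methoxy-3-[(methoxymethoxy)methyl]-2,3-dihydro-1-benzofuran
Product: 30 (3S,4S)-4-{4-(benzyloxy)-3-[(4S,5S)-4-(4-benzyloxy-3-methoxyphenyl)-1,3-dioxan-5-yl]-5-methoxybenzyl}-3-({(2R,3S)-2-[4-(benzyloxy)-3-methoxyphenyl]-7-methoxy-3-[(methoxymethoxy)methyl]-2,3-dihydro-1-benzofuran-5-yl}methyl)dihydrofuran-2(3H)-one, via lithium enolate 29 (not isolated)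
Conditions: LiN(SiMe3)2, THF, −78 °C; then 28, −78 → −40 °C
Reagents that add atoms: none
Why: Enolate alkylation of a β-benzyl-γ-butyrolactone, in which the benzylic bromide approaches anti to the C4 substituent and so sets C3 (S) trans to C4, while the dioxane keeps the arm diol inert to base.

Step 21
Reactants: 30 (3S,4S)-4-{4-(benzyloxy)-3-[(4S,5S)-4-(4-benzyloxy-3-methoxyphenyl)-1,3-dioxan-5-yl]-5-methoxybenzyl}-3-({(2R,3S)-2-[4-(benzyloxy)-3-methoxyphenyl]-7-methoxy-3-[(methoxymethoxy)methyl]-2,3-dihydro-1-benzofuran-5-yl}methyl)dihydrofuran-2(3H)-one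
Product: 32 (3S,4S)-4-{4-(benzyloxy)-3-[(1S,2S)-1-(4-benzyloxy-3-methoxyphenyl)-1,3-dihydroxypropan-2-yl]-5-methoxybenzyl}-3-({(2R,3S)-2-[4-(benzyloxy)-3-methoxyphenyl]-3-(hydroxymethyl)-7-methoxy-2,3-dihydro-1-benzofuran-5-yl}methyl)dihydrofuran-2(3H)-one, via bis(bipyridinium) triflate 31 (not isolated)
Conditions: Me3SiOTf, 2,2'-bipyridyl, CH2Cl2, 0 °C → rt; then H2O, rt; NaHCO3 work-up
Reagents that add atoms: none
Why: Silyl triflate–bipyridyl cleavage of O–CH2–O units: the pyridine nitrogen attacks the acetal carbon of the silyl-activated formal and MOM ether to give N,O-acetal pyridinium salts that water hydrolyses, so no benzylic C–O bond has to ionise, C7 keeps its configuration, and the benzylated ring A oxygen cannot cyclise onto C7.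

Step 22
Reactants: 32 (3S,4S)-4-{4-(benzyloxy)-3-[(1S,2S)-1-(4-benzyloxy-3-methoxyphenyl)-1,3-dihydroxypropan-2-yl]-5-methoxybenzyl}-3-({(2R,3S)-2-[4-(benzyloxy)-3-methoxyphenyl]-3-(hydroxymethyl)-7-methoxy-2,3-dihydro-1-benzofuran-5-yl}methyl)dihydrofuran-2(3H)-one
Product: 33 (3S,4S)-4-{3-[(1S,2S)-1,3-dihydroxy-1-(4-hydroxy-3-methoxyphenyl)propan-2-yl]-4-hydroxy-5-methoxybenzyl}-3-{[(2R,3S)-2-(4-hydroxy-3-methoxyphenyl)-3-(hydroxymethyl)-7-methoxy-2,3-dihydro-1-benzofuran-5-yl]methyl}dihydrofuran-2(3H)-one (CNP0199264.1)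
Conditions: H2 (1 bar), 10% Pd/C, EtOAc–EtOH, rt
Reagents that add atoms: none
Why: Catalytic hydrogenolysis of the three aryl benzyl ethers is neutral and faster than cleavage of the benzylic C–OH and dihydrofuran C–O bonds, so the acid that would close ring A onto C7 is avoided.

Compound list

1 | 5-bromovanillin (3-bromo-4-hydroxy-5-methoxybenzaldehyde) | COc1cc(C=O)cc(Br)c1O | starting material
2 | 3-bromo-5-methoxy-4-(methoxymethoxy)benzaldehyde | COCOc1c(Br)cc(C=O)cc1OC | intermediate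
3 | dimethyl succinate | COC(=O)CCC(=O)OC | starting material
4 | (E)-4-[3-bromo-5-methoxy-4-(methoxymethoxy)phenyl]-3-(methoxycarbonyl)but-3-enoic acid | COCOc1c(Br)cc(/C=C(\CC(=O)O)C(=O)OC)cc1OC | intermediate
5 | (S)-4-[3-bromo-5-methoxy-4-(methoxymethoxy)phenyl]-3-(methoxycarbonyl)butanoic acid | COCOc1c(Br)cc(C[C@@H](CC(=O)O)C(=O)OC)cc1OC | intermediate
6 | potassium (S)-4-[3-bromo-5-methoxy-4-(methoxymethoxy)phenyl]-3-(hydroxymethyl)butanoate | COCOc1c(Br)cc(C[C@@H](CC(=O)[O-])CO)cc1OC.[K+] | intermediate (not isolated)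
7 | (S)-4-(3-bromo-4-hydroxy-5-methoxybenzyl)dihydrofuran-2(3H)-one | COc1cc(C[C@@H]2COC(=O)C2)cc(Br)c1O | intermediate
8 | 2-bromo-6-methoxy-4-{[(S)-5-oxotetrahydrofuran-3-yl]methyl}phenyl pivalate | COc1cc(C[C@@H]2COC(=O)C2)cc(Br)c1OC(=O)C(C)(C)C | intermediate
9 | 4-(benzyloxy)-3-methoxybenzaldehyde | COc1cc(C=O)ccc1OCc1ccccc1 | starting material
10 | 4-benzyloxy-3-methoxystyrene | COc1cc(C=C)ccc1OCc1ccccc1 | intermediate
11 | 2-[(E)-2-(4-benzyloxy-3-methoxyphenyl)ethenyl]-6-methoxy-4-{[(S)-5-oxotetrahydrofuran-3-yl]methyl}phenyl pivalate (key-step precursor) | COc1cc(C[C@@H]2COC(=O)C2)cc(/C=C/c2ccc(OCc3ccccc3)c(OC)c2)c1OC(=O)C(C)(C)C | intermediate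
12 | formaldehyde (used as paraformaldehyde) | C=O | starting material
13 | 2-[(4S,5S)-4-(4-benzyloxy-3-methoxyphenyl)-1,3-dioxan-5-yl]-6-methoxy-4-{[(S)-5-oxotetrahydrofuran-3-yl]methyl}phenyl pivalate (key-step product, trans-dioxane) | COc1cc(C[C@@H]2COC(=O)C2)cc([C@H]2COCO[C@@H]2c2ccc(OCc3ccccc3)c(OC)c2)c1OC(=O)C(C)(C)C | intermediate
14 | dilithium (S)-4-{3-[(4S,5S)-4-(4-benzyloxy-3-methoxyphenyl)-1,3-dioxan-5-yl]-5-methoxy-4-oxidophenyl}-3-(hydroxymethyl)butanoate | COc1cc(C[C@@H](CC(=O)[O-])CO)cc([C@H]2COCO[C@@H]2c2ccc(OCc3ccccc3)c(OC)c2)c1[O-].[Li+].[Li+] | intermediate (not isolated)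
15 | (S)-4-{3-[(4S,5S)-4-(4-benzyloxy-3-methoxyphenyl)-1,3-dioxan-5-yl]-4-hydroxy-5-methoxybenzyl}dihydrofuran-2(3H)-one | COc1cc(C[C@@H]2COC(=O)C2)cc([C@H]2COCO[C@@H]2c2ccc(OCc3ccccc3)c(OC)c2)c1O | intermediate
16 | (S)-4-{4-(benzyloxy)-3-[(4S,5S)-4-(4-benzyloxy-3-methoxyphenyl)-1,3-dioxan-5-yl]-5-methoxybenzyl}dihydrofuran-2(3H)-one | COc1cc(C[C@@H]2COC(=O)C2)cc([C@H]2COCO[C@@H]2c2ccc(OCc3ccccc3)c(OC)c2)c1OCc1ccccc1 | intermediate
17 | methyl 4-hydroxy-3-iodo-5-methoxybenzoate (methyl 5-iodovanillate) | COC(=O)c1cc(I)c(O)c(OC)c1 | starting material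
18 | [4-(benzyloxy)-3-methoxyphenyl]methanol | COc1cc(CO)ccc1OCc1ccccc1 | starting material
19 | methyl 4-{[4-(benzyloxy)-3-methoxybenzyl]oxy}-3-iodo-5-methoxybenzoate | COC(=O)c1cc(I)c(OCc2ccc(OCc3ccccc3)c(OC)c2)c(OC)c1 | intermediate
20 | methyl 4-{[4-(benzyloxy)-3-methoxybenzyl]oxy}-3-methoxy-5-(2-methoxy-2-oxoethyl)benzoate | COC(=O)Cc1cc(C(=O)OC)cc(OC)c1OCc1ccc(OCc2ccccc2)c(OC)c1 | intermediate
21 | methyl 4-{[4-(benzyloxy)-3-methoxybenzyl]oxy}-3-(1-diazo-2-methoxy-2-oxoethyl)-5-methoxybenzoate | COC(=O)C(=[N+]=[N-])c1cc(C(=O)OC)cc(OC)c1OCc1ccc(OCc2ccccc2)c(OC)c1 | intermediate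
22 | dimethyl (2R,3S)-2-[4-(benzyloxy)-3-methoxyphenyl]-7-methoxy-2,3-dihydro-1-benzofuran-3,5-dicarboxylate (cis) | COC(=O)c1cc(OC)c2c(c1)[C@H](C(=O)OC)[C@H](c1ccc(OCc3ccccc3)c(OC)c1)O2 | intermediate (not isolated)
23 | dimethyl (2R,3R)-2-[4-(benzyloxy)-3-methoxyphenyl]-7-methoxy-2,3-dihydro-1-benzofuran-3,5-dicarboxylate (trans) | COC(=O)c1cc(OC)c2c(c1)[C@@H](C(=O)OC)[C@H](c1ccc(OCc3ccccc3)c(OC)c1)O2 | intermediate
24 | {(2R,3S)-2-[4-(benzyloxy)-3-methoxyphenyl]-7-methoxy-2,3-dihydro-1-benzofuran-3,5-diyl}dimethanol (trans) | OCc1cc(OC)c2c(c1)[C@@H](CO)[C@H](c1ccc(OCc3ccccc3)c(OC)c1)O2 | intermediate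
25 | (2R,3S)-2-[4-(benzyloxy)-3-methoxyphenyl]-3-(hydroxymethyl)-7-methoxy-2,3-dihydro-1-benzofuran-5-carbaldehyde | O=Cc1cc(OC)c2c(c1)[C@@H](CO)[C@H](c1ccc(OCc3ccccc3)c(OC)c1)O2 | intermediate
26 | (2R,3S)-2-[4-(benzyloxy)-3-methoxyphenyl]-7-methoxy-3-[(methoxymethoxy)methyl]-2,3-dihydro-1-benzofuran-5-carbaldehyde | O=Cc1cc(OC)c2c(c1)[C@@H](COCOC)[C@H](c1ccc(OCc3ccccc3)c(OC)c1)O2 | intermediate
27 | {(2R,3S)-2-[4-(benzyloxy)-3-methoxyphenyl]-7-methoxy-3-[(methoxymethoxy)methyl]-2,3-dihydro-1-benzofuran-5-yl}methanol | OCc1cc(OC)c2c(c1)[C@@H](COCOC)[C@H](c1ccc(OCc3ccccc3)c(OC)c1)O2 | intermediate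
28 | (2R,3S)-2-[4-(benzyloxy)-3-methoxyphenyl]-5-(bromomethyl)-7-methoxy-3-[(methoxymethoxy)methyl]-2,3-dihydro-1-benzofuran | BrCc1cc(OC)c2c(c1)[C@@H](COCOC)[C@H](c1ccc(OCc3ccccc3)c(OC)c1)O2 | intermediate
29 | lithium enolate of 16 (lithium 4,5-dihydrofuran-2-olate carrying the ring A benzyl group at C4) | COc1cc(C[C@@H]2COC(O[Li])=C2)cc([C@H]2COCO[C@@H]2c2ccc(OCc3ccccc3)c(OC)c2)c1OCc1ccccc1 | intermediate (not isolated)
30 | (3S,4S)-4-{4-(benzyloxy)-3-[(4S,5S)-4-(4-benzyloxy-3-methoxyphenyl)-1,3-dioxan-5-yl]-5-methoxybenzyl}-3-({(2R,3S)-2-[4-(benzyloxy)-3-methoxyphenyl]-7-methoxy-3-[(methoxymethoxy)methyl]-2,3-dihydro-1-benzofuran-5-yl}methyl)dihydrofuran-2(3H)-one | COc1cc(C[C@@H]2COC(=O)[C@H]2Cc2cc(OC)c3c(c2)[C@@H](COCOC)[C@H](c2ccc(OCc4ccccc4)c(OC)c2)O3)cc([C@H]2COCO[C@@H]2c2ccc(OCc3ccccc3)c(OC)c2)c1OCc1ccccc1 | intermediate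
31 | bis(2,2'-bipyridin-1-ium) bis(triflate) from 30 in which O7 and the dihydrobenzofuran CH2O each carry a CH2–N(bipyridinium) group and O9 carries SiMe3 (drawn as the regioisomer expected from silylation of the less hindered oxygen) | COc1cc(C[C@@H]2COC(=O)[C@H]2Cc2cc(OC)c3c(c2)[C@@H](COC[n+]2ccccc2-c2ccccn2)[C@H](c2ccc(OCc4ccccc4)c(OC)c2)O3)cc([C@@H](CO[Si](C)(C)C)[C@H](OC[n+]2ccccc2-c2ccccn2)c2ccc(OCc3ccccc3)c(OC)c2)c1OCc1ccccc1.[O-]S(=O)(=O)C(F)(F)F.[O-]S(=O)(=O)C(F)(F)F | intermediate (not isolated)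
32 | (3S,4S)-4-{4-(benzyloxy)-3-[(1S,2S)-1-(4-benzyloxy-3-methoxyphenyl)-1,3-dihydroxypropan-2-yl]-5-methoxybenzyl}-3-({(2R,3S)-2-[4-(benzyloxy)-3-methoxyphenyl]-3-(hydroxymethyl)-7-methoxy-2,3-dihydro-1-benzofuran-5-yl}methyl)dihydrofuran-2(3H)-one | COc1cc(C[C@@H]2COC(=O)[C@H]2Cc2cc(OC)c3c(c2)[C@@H](CO)[C@H](c2ccc(OCc4ccccc4)c(OC)c2)O3)cc([C@@H](CO)[C@H](O)c2ccc(OCc3ccccc3)c(OC)c2)c1OCc1ccccc1 | intermediate
33 | (3S,4S)-4-{3-[(1S,2S)-1,3-dihydroxy-1-(4-hydroxy-3-methoxyphenyl)propan-2-yl]-4-hydroxy-5-methoxybenzyl}-3-{[(2R,3S)-2-(4-hydroxy-3-methoxyphenyl)-3-(hydroxymethyl)-7-methoxy-2,3-dihydro-1-benzofuran-5-yl]methyl}dihydrofuran-2(3H)-one (CNP0199264.1) | COc1cc([C@@H](O)[C@H](CO)c2cc(C[C@@H]3COC(=O)[C@H]3Cc3cc(OC)c4c(c3)[C@@H](CO)[C@H](c3ccc(O)c(OC)c3)O4)cc(OC)c2O)ccc1O | target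

Total step count: 22. Longest linear sequence: 12 steps (steps 1–5, 7–10 and 20–22; the dihydrobenzofuran branch, steps 11–22, is equally long).

Steps most likely to fail

Step 8 (Prins dioxane formation). The bulky stilbene may not fit the confined catalyst pocket, so conversion may be poor. Enantiofacial selection on a 1,2-diaryl alkene may be low. Reversible ionisation at C7 or a retro-Prins pathway may erode selectivity, and the electron-rich arenes may be hydroxymethylated. The fallback builds the arm by an auxiliary-controlled anti-aldol reaction instead; it sets out from 7 and comes back at 16. Phenol 7 would be benzylated (BnBr, K2CO3, DMF) to (S)-4-[4-(benzyloxy)-3-bromo-5-methoxybenzyl]dihydrofuran-2(3H)-one F1. Negishi coupling with BrZnCH2CO2tBu (Pd2(dba)3, XPhos, THF) would give the tert-butyl arylacetate F2, and TFA in CH2Cl2 the arylacetic acid F3. Acylation of (S)-4-benzyloxazolidin-2-one through the mixed pivalic anhydride (PivCl, Et3N, LiCl, THF) would give the N-arylacetyl oxazolidinone F4. A MgCl2-catalysed anti-aldol reaction with aldehyde 9 (Et3N, Me3SiCl, EtOAc) would give the silylated anti-aldol adduct F5; the auxiliary sets C8 through the chelated enolate and the anti transition state sets C7. NaBH4 in wet THF with a citric acid work-up would remove auxiliary and silyl group and give the anti-1,3-diol F6 without touching the lactone. CH2(OMe)2 with LiBr and catalytic TsOH would then close the trans-dioxane 16.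

Step 21 (formal and MOM cleavage). Silyl-assisted ionisation of the benzylic C7–O bond or of the dihydrobenzofuran C2–O bond may compete with attack at the acetal carbon and cause epimerisation or oligomerisation. The hindered formal may also open incompletely. The fallback inverts the order of unmasking and passes through electron-poor aryl acetates; it sets out from 30 and comes back at 33. Hydrogenolysis of 30 (H2, Pd/C, EtOAc–EtOH) would give the triphenol F7 with dioxane and MOM ether intact. Ac2O in pyridine would give the triacetate F8, in which each benzylic C–O bond faces an acyloxy-substituted ring and ring A cannot cyclise. The formal and the MOM ether would then be cleaved on this deactivated substrate (Me3SiOTf, 2,2'-bipyridyl; then H2O) to the triacetate tetraol F9. Hydrazine hydrate in THF–MeOH at 0 °C would remove the three aryl acetates by aminolysis, leaving the lactone closed, and give 33.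

Step 20 (fragment-joining alkylation). Alkylation by the hindered enolate may be slow enough for the para-alkoxybenzyl bromide to decompose, and proton transfer between product and enolate may lead to double alkylation. The fallback forms the same C–C bond by aldol addition and removes the extra oxygen by a radical reaction; it sets out from 16 and 26 and comes back at 30. The lithium enolate of 16 (LiN(SiMe3)2, THF, −78 °C) would add to aldehyde 26 anti to the C4 substituent to give the β-hydroxy lactone F10; its carbinol centre may be a mixture, which does not matter. PhOC(S)Cl with pyridine would give the O-phenyl thionocarbonate F11. Barton–McCombie deoxygenation (Bu3SnH, AIBN, toluene, 80 °C) would then give 30.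

Further compounds

F1 | step 8 | (S)-4-[4-(benzyloxy)-3-bromo-5-methoxybenzyl]dihydrofuran-2(3H)-one | COc1cc(C[C@@H]2COC(=O)C2)cc(Br)c1OCc1ccccc1
F2 | step 8 | tert-butyl 2-{2-(benzyloxy)-3-methoxy-5-[((S)-5-oxotetrahydrofuran-3-yl)methyl]phenyl}acetate | COc1cc(C[C@@H]2COC(=O)C2)cc(CC(=O)OC(C)(C)C)c1OCc1ccccc1
F3 | step 8 | 2-{2-(benzyloxy)-3-methoxy-5-[((S)-5-oxotetrahydrofuran-3-yl)methyl]phenyl}acetic acid | COc1cc(C[C@@H]2COC(=O)C2)cc(CC(=O)O)c1OCc1ccccc1
F4 | step 8 | (S)-4-benzyl-3-(2-{2-(benzyloxy)-3-methoxy-5-[((S)-5-oxotetrahydrofuran-3-yl)methyl]phenyl}acetyl)oxazolidin-2-one | O=C(Cc1cc(C[C@@H]2COC(=O)C2)cc(OC)c1OCc1ccccc1)N1C(=O)OC[C@@H]1Cc1ccccc1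
F5 | step 8 | (S)-4-benzyl-3-[(2R,3S)-2-{2-(benzyloxy)-3-methoxy-5-[((S)-5-oxotetrahydrofuran-3-yl)methyl]phenyl}-3-(4-benzyloxy-3-methoxyphenyl)-3-(trimethylsilyloxy)propanoyl]oxazolidin-2-one | COc1cc(C[C@@H]2COC(=O)C2)cc([C@@H](C(=O)N2C(=O)OC[C@@H]2Cc2ccccc2)[C@H](O[Si](C)(C)C)c2ccc(OCc3ccccc3)c(OC)c2)c1OCc1ccccc1
F6 | step 8 | (S)-4-{4-(benzyloxy)-3-[(1S,2S)-1-(4-benzyloxy-3-methoxyphenyl)-1,3-dihydroxypropan-2-yl]-5-methoxybenzyl}dihydrofuran-2(3H)-one | COc1cc(C[C@@H]2COC(=O)C2)cc([C@@H](CO)[C@H](O)c2ccc(OCc3ccccc3)c(OC)c2)c1OCc1ccccc1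
F7 | step 21 | (3S,4S)-4-{4-hydroxy-3-[(4S,5S)-4-(4-hydroxy-3-methoxyphenyl)-1,3-dioxan-5-yl]-5-methoxybenzyl}-3-({(2R,3S)-2-(4-hydroxy-3-methoxyphenyl)-7-methoxy-3-[(methoxymethoxy)methyl]-2,3-dihydro-1-benzofuran-5-yl}methyl)dihydrofuran-2(3H)-one | COc1cc(C[C@@H]2COC(=O)[C@H]2Cc2cc(OC)c3c(c2)[C@@H](COCOC)[C@H](c2ccc(O)c(OC)c2)O3)cc([C@H]2COCO[C@@H]2c2ccc(O)c(OC)c2)c1O
F8 | step 21 | triacetate of F7 (all three phenols acetylated) | COc1cc(C[C@@H]2COC(=O)[C@H]2Cc2cc(OC)c3c(c2)[C@@H](COCOC)[C@H](c2ccc(OC(C)=O)c(OC)c2)O3)cc([C@H]2COCO[C@@H]2c2ccc(OC(C)=O)c(OC)c2)c1OC(C)=O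
F9 | step 21 | tri-O-aryl acetate of 33 (the three phenols acetylated, the four aliphatic hydroxyl groups free) | COc1cc(C[C@@H]2COC(=O)[C@H]2Cc2cc(OC)c3c(c2)[C@@H](CO)[C@H](c2ccc(OC(C)=O)c(OC)c2)O3)cc([C@@H](CO)[C@H](O)c2ccc(OC(C)=O)c(OC)c2)c1OC(C)=O
F10 | step 20 | aldol adduct of 16 and 26: (3R,4S)-lactone, trans as in 30, carrying CH(OH) in place of the new benzylic CH2 (carbinol configuration undefined) | COc1cc(C[C@@H]2COC(=O)[C@H]2C(O)c2cc(OC)c3c(c2)[C@@H](COCOC)[C@H](c2ccc(OCc4ccccc4)c(OC)c2)O3)cc([C@H]2COCO[C@@H]2c2ccc(OCc3ccccc3)c(OC)c2)c1OCc1ccccc1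
F11 | step 20 | O-phenyl thionocarbonate of F10 | COc1cc(C[C@@H]2COC(=O)[C@H]2C(OC(=S)Oc2ccccc2)c2cc(OC)c3c(c2)[C@@H](COCOC)[C@H](c2ccc(OCc4ccccc4)c(OC)c2)O3)cc([C@H]2COCO[C@@H]2c2ccc(OCc3ccccc3)c(OC)c2)c1OCc1ccccc1
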